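**Retrosynthetic overview**
- C8–OMe stereocentre: made last from an achiral 8,8-dimethoxy ketal; one C–O bond is kept and the other is replaced by hydride delivered anti to the C5 octyl group (gives cis-5,8).
- N-methoxy-4-pyridone: N1–C2 and N1–C8a bonds by exchanging the ring oxygen of a fused 4-pyranone with MeONH2; the pyranone O1–C2 bond by amide-acetal annulation of a 2-(methoxyacetyl)cyclohexanone (ring-forming C–O, then C–N).
- C4a–C4 bond and C5 stereocentre: tandem copper-catalysed asymmetric conjugate addition of octylmagnesium bromide and enolate C-acylation on 6,6-dimethoxycyclohex-2-en-1-one; the ketal blocks C8, so only one enolate and one condensable methylene exist.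
- The enone comes from cyclohexane-1,2-dione (mono-ketalisation, dehydrogenation). Ring order: carbocycle (bought) → pyranone → pyridone.

Assumption: the sense of induction of CuCl/TaniaPhos (1-[(dimethylamino)(2-diphenylphosphinophenyl)methyl]-2-(diphenylphosphino)ferrocene) on this ketal-bearing enone is taken from cyclohexenone; the ligand antipode that gives the (S)-configured octyl-bearing centre is used.

**Step 1**
Reactants: 1 cyclohexane-1,2-dione; 2 trimethyl orthoformate
Product: 3 2,2-dimethoxycyclohexan-1-one
Conditions: HC(OMe)3 (1.1 equiv), MeOH, H2SO4 (cat.), 0 → 25 °C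
Reagents that add atoms: trimethyl orthoformate, COC(OC)OC; methanol, CO
Why: Acid-catalysed ketalisation (orthoformate method) with one equivalent of orthoformate stops at the mono-ketal because the remaining carbonyl is hindered and inductively deactivated by the adjacent ketal.

**Step 2**
Reactants: 3 2,2-dimethoxycyclohexan-1-one
Product: 6 6,6-dimethoxycyclohex-2-en-1-one, via lithium enolate 4 (not isolated), via sulfilimine adduct 5 (not isolated)
Conditions: LiN(i-Pr)2 (1.1 equiv), THF, −78 °C; then PhS(Cl)=N-t-Bu (1.2 equiv), −78 °C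
Reagents that add atoms: none
Why: The other α-carbon is quaternary, so deprotonation gives a single enolate, and its S-sulfinimidoylation followed by in situ syn-elimination (Mukaiyama one-pot ketone dehydrogenation) gives the enone under basic conditions at −78 °C, where the ketal cannot lose methanol.

**Step 3**
Reactants: 6 6,6-dimethoxycyclohex-2-en-1-one; 7 octylmagnesium bromide; 8 methoxyacetyl chloride
Product: 10 (2S,3S)-6,6-dimethoxy-2-(2-methoxyacetyl)-3-octylcyclohexan-1-one, via magnesium enolate 9 (not isolated)
Conditions: n-C8H17MgBr (1.2 equiv), CuCl (5 mol%), TaniaPhos (6 mol%, enantiomer giving the (3S) product), Et2O, −40 °C; then cannulate into MeOCH2COCl (1.5 equiv), Et2O, −78 → 0 °C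
Reagents that add atoms: octylmagnesium bromide, CCCCCCCC[Mg]Br; methoxyacetyl chloride, COCC(=O)Cl
Why: Copper-catalysed asymmetric conjugate addition of the Grignard reagent with a chiral ferrocenyl diphosphine (Feringa-type) sets the octyl-bearing centre (S) by catalyst control while the flanking ketal hinders 1,2-addition, and the magnesium enolate formed regiospecifically at C-2 is C-acylated by the acid chloride in ether (tandem conjugate addition–enolate acylation; the C-2 configuration does not matter because the 1,3-diketone enolises).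

**Step 4**
Reactants: 10 (2S,3S)-6,6-dimethoxy-2-(2-methoxyacetyl)-3-octylcyclohexan-1-one; 11 N,N-dimethylacetamide dimethyl acetal; 12 O-methylhydroxylamine hydrochloride
Product: 15 (S)-1,3,8,8-tetramethoxy-2-methyl-5-octyl-5,6,7,8-tetrahydroquinolin-4(1H)-one, via enaminone 13 (not isolated), via pyranone ketal 14 (not isolated)
Conditions: MeC(OMe)2NMe2 (1.5 equiv), PhMe, 110 °C; evaporate; then MeONH2·HCl (3 equiv), NaOAc (3 equiv), MeOH, 65 °C
Reagents that add atoms: N,N-dimethylacetamide dimethyl acetal, CN(C)C(C)(OC)OC; O-methylhydroxylamine hydrochloride, CON.Cl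
Why: The methoxyacetyl CH2 is the only condensable methylene (C-6 is blocked), so the amide acetal gives the enaminone, the ring enol oxygen closes on it with loss of Me2NH to the 4-pyranone (C–O ring closure), and methoxyamine then adds at C-2, opens the ring and recloses on C-8a with loss of water (pyranone-to-4-pyridone exchange, both C–N bonds), while C-8 is still an achiral ketal and C-5 cannot enolise.

**Step 5**
Reactants: 15 (S)-1,3,8,8-tetramethoxy-2-methyl-5-octyl-5,6,7,8-tetrahydroquinolin-4(1H)-one
Product: 16 Waltherione K [(5S,8R)-1,3,8-trimethoxy-2-methyl-5-octyl-5,6,7,8-tetrahydroquinolin-4(1H)-one]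
Conditions: Et3SiH (5 equiv), CF3CO2H, 25 → 50 °C; NaHCO3 (aq)
Reagents that add atoms: none
Why: Proposed new method: diastereoselective silane mono-reduction of a gem-dimethoxy ketal that sits next to an N-alkoxy-4-pyridone, not yet shown on so deactivated a ketal or with 1,4-remote control; in CF3CO2H the pyridone is O-protonated, the ketal ionises (slowly, hence neat acid and gentle heating) to the C-8 methyl oxocarbenium ion, and Et3SiH delivers hydride axially to the face anti to the C-5 octyl group, which 1,3-allylic (peri) strain with the O-4 substituent holds pseudoaxial, so hydrogen enters trans to octyl and the surviving methoxy group ends cis (8R); the product monoether has no second oxygen to support ionisation next to the protonated ring, so reduction stops there; closest known reaction type: Kursanov–Parnes ionic hydrogenation (R3SiH/acid reduction of ketals to ethers) with axial hydride delivery to six-membered cyclic oxocarbenium ions.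

**Compound list**
1 | cyclohexane-1,2-dione | O=C1CCCCC1=O | starting material
2 | trimethyl orthoformate | COC(OC)OC | starting material
3 | 2,2-dimethoxycyclohexan-1-one | COC1(OC)CCCCC1=O | intermediate
4 | lithium 6,6-dimethoxycyclohex-1-en-1-olate | COC1(OC)CCCC=C1O[Li] | intermediate
5 | 2-(N-tert-butyl-S-phenylsulfinimidoyl)-6,6-dimethoxycyclohexan-1-one | COC1(OC)CCCC(C1=O)S(=NC(C)(C)C)c1ccccc1 | intermediate
6 | 6,6-dimethoxycyclohex-2-en-1-one | COC1(OC)CCC=CC1=O | intermediate
7 | octylmagnesium bromide | CCCCCCCC[Mg]Br | starting material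
8 | methoxyacetyl chloride | COCC(=O)Cl | starting material
9 | bromomagnesium (S)-6,6-dimethoxy-3-octylcyclohex-1-en-1-olate | CCCCCCCC[C@H]1CCC(OC)(OC)C(O[Mg]Br)=C1 | intermediate
10 | (2S,3S)-6,6-dimethoxy-2-(2-methoxyacetyl)-3-octylcyclohexan-1-one (largely enolised) | CCCCCCCC[C@H]1CCC(OC)(OC)C(=O)[C@@H]1C(=O)COC | intermediate
11 | N,N-dimethylacetamide dimethyl acetal (1,1-dimethoxy-N,N-dimethylethan-1-amine) | CN(C)C(C)(OC)OC | starting material
12 | O-methylhydroxylamine hydrochloride | CON.Cl | starting material
13 | (2S,3S)-2-[3-(dimethylamino)-2-methoxybut-2-enoyl]-6,6-dimethoxy-3-octylcyclohexan-1-one (E/Z mixture) | CCCCCCCC[C@H]1CCC(OC)(OC)C(=O)[C@@H]1C(=O)C(OC)=C(C)N(C)C | intermediate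
14 | (S)-3,8,8-trimethoxy-2-methyl-5-octyl-5,6,7,8-tetrahydro-4H-chromen-4-one | CCCCCCCC[C@H]1CCC(OC)(OC)C2=C1C(=O)C(OC)=C(C)O2 | intermediate
15 | (S)-1,3,8,8-tetramethoxy-2-methyl-5-octyl-5,6,7,8-tetrahydroquinolin-4(1H)-one | CCCCCCCC[C@H]1CCC(OC)(OC)c2c1c(=O)c(OC)c(C)n2OC | intermediate
16 | Waltherione K, (5S,8R)-1,3,8-trimethoxy-2-methyl-5-octyl-5,6,7,8-tetrahydroquinolin-4(1H)-one | CCCCCCCC[C@H]1CC[C@@H](OC)c2c1c(=O)c(OC)c(C)n2OC | target

**Step count and risks**
Total step count: 5. Longest linear sequence: 5 (fully linear).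

The three steps most likely to fail:

Step 3 (tandem conjugate addition–acylation). The ketal oxygens may chelate magnesium or copper and erode the ee, and the hindered enolate may be O-acylated or quenched by the acidic product. The fallback sets out from 6 and separates the two events. Conjugate addition of (E)-oct-1-en-1-ylboronic acid with Rh(acac)(C2H4)2 and (S)-BINAP in dioxane/H2O at 100 °C (Hayashi–Miyaura) gives (S)-6,6-dimethoxy-3-[(E)-oct-1-en-1-yl]cyclohexan-1-one F1. Hydrogenation (H2, Pd/C, EtOAc) gives (S)-6,6-dimethoxy-3-octylcyclohexan-1-one F2. This ketone can enolise only toward C-2, so soft-enolisation C-acylation (MgBr2·OEt2, i-Pr2NEt, CH2Cl2, methoxyacetyl chloride 8) returns to the route at 10.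

Step 4 (pyranone-to-N-methoxypyridone exchange). Methoxyamine is a weak nucleophile, and reclosure at C-8a is hindered by the neighbouring ketal. The fallback sets out from 10: the amide-acetal annulation is run alone and pyranone 14 is isolated. The smaller and more nucleophilic NH2OH·HCl (pyridine, EtOH, 80 °C) gives (S)-1-hydroxy-3,8,8-trimethoxy-2-methyl-5-octyl-5,6,7,8-tetrahydroquinolin-4(1H)-one F3. O-Methylation of the N-hydroxy group (MeI, K2CO3, DMF, 25 °C) returns to the route at 15.

Step 5 (the proposed new step). Ionisation of the ketal next to the protonated pyridone may be too slow, or the reaction may stop at the enol ether or ketone. The fallback uses known chemistry, sets out from 15 and passes through the ketone. Hydrolysis (2 M HCl, THF, 50 °C) gives (S)-1,3-dimethoxy-2-methyl-5-octyl-6,7-dihydroquinoline-4,8(1H,5H)-dione F4. Reduction with LiBH(s-Bu)3 (THF, −78 °C; hydride enters anti to the pseudoaxial octyl group) gives (5S,8R)-8-hydroxy-1,3-dimethoxy-2-methyl-5-octyl-5,6,7,8-tetrahydroquinolin-4(1H)-one F5. Williamson methylation (NaH, MeI, THF, 0 °C) returns to the route at 16.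

**Further compounds**
F1 | step 3 | (S)-6,6-dimethoxy-3-[(E)-oct-1-en-1-yl]cyclohexan-1-one | CCCCCC/C=C/[C@H]1CCC(OC)(OC)C(=O)C1
F2 | step 3 | (S)-6,6-dimethoxy-3-octylcyclohexan-1-one | CCCCCCCC[C@H]1CCC(OC)(OC)C(=O)C1
F3 | step 4 | (S)-1-hydroxy-3,8,8-trimethoxy-2-methyl-5-octyl-5,6,7,8-tetrahydroquinolin-4(1H)-one | CCCCCCCC[C@H]1CCC(OC)(OC)c2c1c(=O)c(OC)c(C)n2O
F4 | step 5 | (S)-1,3-dimethoxy-2-methyl-5-octyl-6,7-dihydroquinoline-4,8(1H,5H)-dione | CCCCCCCC[C@H]1CCC(=O)c2c1c(=O)c(OC)c(C)n2OC
F5 | step 5 | (5S,8R)-8-hydroxy-1,3-dimethoxy-2-methyl-5-octyl-5,6,7,8-tetrahydroquinolin-4(1H)-one | CCCCCCCC[C@H]1CC[C@@H](O)c2c1c(=O)c(OC)c(C)n2OC
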